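**Plan**
1. Ring carbons are numbered C1 (bearing CH2OAc) to C10. C1 and C2, with the CH2O carbon on C1 and the carboxyl carbon on C2 cis across the tetrasubstituted C1=C2 alkene, are the β-carbon, α-carbon, C5 and C2 of a furan-2(5H)-one ring. 3,4-Dibromofuran-2(5H)-one therefore supplies this alkene with locked geometry and two C–Br bonds of unequal reactivity.
2. Retrosynthesis: acetate and acid go back to the lactone; C4–C5 is cut (ring-closing Stille) and C5=C6 (Takai iodo-olefination); then C2–C3 and C10–C1 are cut at the dibromobutenolide, leaving (Z)-1,2-bis(tributylstannyl)ethene and a C6–C10 alkylborate.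
3. The C6–C10 piece is cut at the bond from C7 to the furylethyl chain (conjugate addition to (R)-3,4-dimethylcyclohex-2-enone); the ring is cleaved next to the carbonyl and the carbonyl carbon is removed by decarboxylative iodination.
4. Forward: side chain plus enone, open-chain C6–C10 iodide, borate, one-flask union with the dibromobutenolide and the distannane; the only new ring (the ten-membered carbocycle) closes at C4–C5; the lactone is opened and acetylated last.
5. Stereochemistry: C8 comes from the enone; C7 from addition anti to the C8 methyl; C1=C2 from the lactone, C3=C4 (Z) from the distannane, C5=C6 (E) from the Takai reaction.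

Key step: step 10

Assumption: (R)-3,4-dimethylcyclohex-2-en-1-one is taken as a purchasable chiral-pool enone (otherwise a few steps from (R)-pulegone).

**Step 1**
Reactants: 1 3-bromofuran
Product: 3 2-(furan-3-yl)ethan-1-ol, via 3-furyllithium 2 (not isolated)
Conditions: n-BuLi, THF, −78 °C; ethylene oxide, BF3·OEt2, −78 °C; H2O
Reagents that add atoms: ethylene oxide C1CO1; n-butyllithium [Li]CCCC (Li only in intermediate 2)
Why: Bromine–lithium exchange at −78 °C gives 3-furyllithium without drift to the 2-position, and BF3-assisted SN2 opening of the epoxide adds the two-carbon alcohol arm.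

**Step 2**
Reactants: 3 2-(furan-3-yl)ethan-1-ol
Product: 4 3-(2-bromoethyl)furan
Conditions: CBr4, PPh3, CH2Cl2, 0 °C
Reagents that add atoms: carbon tetrabromide BrC(Br)(Br)Br
Why: The Appel reaction converts the primary alcohol to the bromide by SN2 displacement of an alkoxyphosphonium ion under neutral conditions that spare the furan.

**Step 3**
Reactants: 4 3-(2-bromoethyl)furan; 5 (R)-3,4-dimethylcyclohex-2-en-1-one
Product: 7 {[(3S,4R)-3-[2-(furan-3-yl)ethyl]-3,4-dimethylcyclohex-1-en-1-yl]oxy}trimethylsilane, via Grignard reagent 6 (not isolated)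
Conditions: Mg, THF, 40 °C; then CuBr·SMe2 (10 mol %), TMSCl, HMPA, 5, THF, −78 → −40 °C; Et3N, pentane
Reagents that add atoms: chlorotrimethylsilane C[Si](C)(C)Cl; magnesium [Mg] (only in intermediate 6)
Why: In this copper-catalysed, TMSCl-accelerated conjugate addition the C4 methyl, held pseudoaxial by allylic strain with the C3 methyl, should direct axial attack to the opposite face, so the quaternary centre (target C7) forms with the side chain trans to that methyl and the enolate is trapped regiospecifically as its silyl enol ether.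

**Step 4**
Reactants: 7 silyl enol ether
Product: 9 (3S,4R)-3-[2-(furan-3-yl)ethyl]-2-hydroxy-3,4-dimethylcyclohexan-1-one (C2 epimers), via silyloxy ketone 8 (not isolated)
Conditions: mCPBA (1.05 equiv), CH2Cl2, −20 °C; then citric acid (cat), MeOH, 0 °C
Reagents that add atoms: mCPBA O=C(OO)c1cccc(Cl)c1
Why: In the Rubottom oxidation the electron-rich enol ether is epoxidised far faster than the 3-alkylfuran at −20 °C, silyl migration gives the α-silyloxy ketone, and mild acidic methanolysis frees the ketol without base-induced ketol shift; the carbinol configuration is irrelevant because that centre is destroyed in step 5.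

**Step 5**
Reactants: 9 α-hydroxy ketone
Product: 11 (4R,5S)-7-(furan-3-yl)-5-(hydroxymethyl)-4,5-dimethylheptanoic acid, via aldehyde acid 10 (not isolated)
Conditions: NaIO4, THF/H2O, 23 °C; then NaHCO3, NaBH4, 0 °C; citric acid to pH 4
Reagents that add atoms: water O
Why: Periodate cleavage of the α-ketol (Malaprade-type, through the ketone hydrate) gives the non-enolisable neopentyl aldehyde and the acid, and NaBH4 then reduces only the aldehyde because the carboxylate is inert.

**Step 6**
Reactants: 11 hydroxy acid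
Product: 13 (4R,5S)-5-{[(tert-butyldimethylsilyl)oxy]methyl}-7-(furan-3-yl)-4,5-dimethylheptanoic acid, via silyl ester 12 (not isolated)
Conditions: TBSCl (2.5 equiv), imidazole, DMF, 23 °C; then K2CO3, MeOH/THF/H2O, 23 °C; citric acid to pH 5
Reagents that add atoms: tert-butyldimethylsilyl chloride CC(C)(C)[Si](C)(C)Cl
Why: Silylation caps both the alcohol and the acid, and the much more labile silyl ester is then hydrolysed selectively by carbonate in methanol while the primary silyl ether stays.

**Step 7**
Reactants: 13 silyl ether acid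
Product: 15 tert-butyl({(2S,3R)-2-[2-(furan-3-yl)ethyl]-5-iodo-2,3-dimethylpentyl}oxy)dimethylsilane, via Barton ester 14 (not isolated)
Conditions: 1-hydroxypyridine-2(1H)-thione, DCC, DMAP (cat), CH2Cl2, 23 °C, dark; then CHI3 (3 equiv), PhH, tungsten lamp, 30 °C
Reagents that add atoms: iodoform IC(I)I; 1-hydroxypyridine-2(1H)-thione On1ccccc1=S (only in intermediate 14)
Why: In the Barton decarboxylative iodination the thiohydroxamate ester fragments in a radical chain, CO2 is lost, and the primary C10 radical abstracts iodine from iodoform faster than it can add to the remote furan.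

**Step 8**
Reactants: 16 hexabutylditin
Product: 17 (Z)-1,2-bis(tributylstannyl)ethene
Conditions: acetylene (1 atm), Pd(PPh3)4 (2 mol %), 1,4-dioxane, 60 °C, dark
Reagents that add atoms: acetylene C#C
Why: Palladium-catalysed distannation of the alkyne proceeds by oxidative addition of the Sn–Sn bond to zerovalent palladium and syn insertion, so both tin groups end up cis.

**Step 9**
Reactants: 15 alkyl iodide
Product: 19 lithium methoxy-ate complex of the C6–C10 B-alkyl-9-BBN, via alkyllithium 18 (not isolated)
Conditions: t-BuLi (2.1 equiv), Et2O, −78 °C; B-methoxy-9-BBN (1.2 equiv), THF, −78 → 23 °C; solution used directly in step 10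
Reagents that add atoms: 9-methoxy-9-borabicyclo[3.3.1]nonane COB1C2CCCC1CCC2; tert-butyllithium [Li]C(C)(C)C
Why: Lithium–iodine exchange at −78 °C is much faster than metalation of the furan, and the primary alkyllithium is captured by the borinate ester to give the tetracoordinate borate used in B-alkyl Suzuki–Miyaura couplings.

**Step 10**
Reactants: 19 lithium alkyl(methoxy)borate; 20 3,4-dibromofuran-2(5H)-one; 17 (Z)-1,2-bis(tributylstannyl)ethene
Product: 22 4-[(3R,4S)-5-[(tert-butyldimethylsilyl)oxy]-4-[2-(furan-3-yl)ethyl]-3,4-dimethylpentyl]-3-[(Z)-2-(tributylstannyl)ethenyl]furan-2(5H)-one, via bromobutenolide 21 (not isolated)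
Conditions: PdCl2(dppf) (8 mol %), AsPh3 (25 mol %), DMF/THF, 0 → 23 °C, 19 added slowly to 20 (1.15 equiv), no added base; then 17 (3 equiv), CuI (30 mol %), 40 °C, dark
Reagents that add atoms: none
Why: Zerovalent palladium inserts first into the β-C–Br bond of 20, a vinylogous acyl bromide, and the tetracoordinate methoxyborate 19 transfers its primary alkyl group without aqueous base, so reductive elimination forms C10–C1 and leaves bromide 21 with only the less reactive α-C–Br bond. Keeping 20 in slight excess and adding 19 slowly leaves no borate for a second alkylation and spares the base-sensitive bromolactone from hydroxide or alkoxide attack. In the second stage the α-bromide undergoes oxidative addition, CuI and the weakly bound AsPh3 speed tin-to-palladium transfer from one end of 17, and reductive elimination forms C2–C3 with retention of the Z geometry. The closest known reaction type is the site-selective sequential Suzuki–Miyaura and Stille coupling of 3,4-dihalofuran-2(5H)-ones, β-position first, here run in one flask on one catalyst charge. No ring closes and no stereocentre forms; the five-membered lactone fixes the geometry of the tetrasubstituted C1=C2 alkene. The step needs β-before-α selectivity, secured by the electronic bias of the bromofuranone, and single coupling of the distannane, secured by its threefold excess, mild temperature and exclusion of light, which keeps the second tin for the ring closure.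

**Step 11**
Reactants: 22 silyl ether stannane
Product: 23 4-[(3R,4S)-4-[2-(furan-3-yl)ethyl]-5-hydroxy-3,4-dimethylpentyl]-3-[(Z)-2-(tributylstannyl)ethenyl]furan-2(5H)-one
Conditions: HF·pyridine, pyridine, THF, 0 → 23 °C
Reagents that add atoms: none
Why: Fluoride-mediated desilylation buffered with excess pyridine should remove the primary silyl ether without protodestannylation of the electron-poor dienylstannane and without the basic conditions that would deprotonate the butenolide.

**Step 12**
Reactants: 23 alcohol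
Product: 24 (2S,3R)-2-[2-(furan-3-yl)ethyl]-2,3-dimethyl-5-{5-oxo-4-[(Z)-2-(tributylstannyl)ethenyl]-2,5-dihydrofuran-3-yl}pentanal
Conditions: Dess–Martin periodinane, pyridine, CH2Cl2, 0 → 23 °C
Reagents that add atoms: none
Why: Dess–Martin oxidation is neutral and tolerates vinylstannanes and furans, and the aldehyde cannot epimerise because its α-carbon (C7) is quaternary.

**Step 13**
Reactants: 24 aldehyde
Product: 25 4-[(3R,4S,5E)-4-[2-(furan-3-yl)ethyl]-6-iodo-3,4-dimethylhex-5-en-1-yl]-3-[(Z)-2-(tributylstannyl)ethenyl]furan-2(5H)-one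
Conditions: CrCl2 (8 equiv), CHI3 (3 equiv), THF/1,4-dioxane, 0 → 23 °C, dark
Reagents that add atoms: iodoform IC(I)I
Why: In the Takai olefination the geminal dichromium carbenoid adds to the aldehyde only (the lactone and the stannane are inert) and elimination should give the E-iodoalkene, favoured further by the bulky quaternary neighbour and the dioxane cosolvent.

**Step 14**
Reactants: 25 iodide stannane
Product: 26 ten-membered-ring butenolide (lactone from the C1 CH2O to the C2 carboxyl; 3Z,5E,7S,8R in target numbering)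
Conditions: Pd2(dba)3 (15 mol %), AsPh3 (1 equiv), CuI (0.5 equiv), DMF, 0.002 M by slow addition, 23 → 40 °C, dark
Reagents that add atoms: none
Why: In this intramolecular Stille coupling zerovalent palladium inserts into the C5–I bond, copper-assisted tin-to-palladium transfer brings in C4, and reductive elimination forms C4–C5 with retention at both alkenes; high dilution favours ring closure, and the temperature is kept at or below 40 °C to avoid six-electron electrocyclisation of the Z-triene.

**Step 15**
Reactants: 26 macrocyclic butenolide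
Product: 28 (1(10)Z,2Z,4E,6S,7R)-10-[(acetyloxy)methyl]-6-[2-(furan-3-yl)ethyl]-6,7-dimethylcyclodeca-1(10),2,4-triene-1-carboxylic acid (CNP0110626.2), via sodium hydroxy carboxylate 27 (not isolated)
Conditions: NaOH (1.1 equiv), THF/H2O, 0 °C; evaporate; Ac2O, DMAP (cat), pyridine, 0 °C; H2O, then NaH2PO4 buffer (pH 4–5)
Reagents that add atoms: sodium hydroxide [Na+].[OH-]; acetic anhydride CC(=O)OC(C)=O
Why: Saponification gives the hydroxy carboxylate, which is stable while basic, and DMAP-catalysed acetylation should cap the primary allylic hydroxyl before the hindered, conjugated carboxylate can act as an acyl donor for recyclisation, after which water hydrolyses any mixed anhydride and mild acidification frees the acid.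

**Compound list**
1 | 3-bromofuran | Brc1ccoc1 | starting material
2 | 3-furyllithium | [Li]c1ccoc1 | intermediate
3 | 2-(furan-3-yl)ethan-1-ol | OCCc1ccoc1 | intermediate
4 | 3-(2-bromoethyl)furan | BrCCc1ccoc1 | intermediate
5 | (R)-3,4-dimethylcyclohex-2-en-1-one | C[C@@H]1CCC(=O)C=C1C | starting material
6 | [2-(furan-3-yl)ethyl]magnesium bromide | Br[Mg]CCc1ccoc1 | intermediate
7 | {[(3S,4R)-3-[2-(furan-3-yl)ethyl]-3,4-dimethylcyclohex-1-en-1-yl]oxy}trimethylsilane | C[C@@H]1CCC(O[Si](C)(C)C)=C[C@@]1(C)CCc1ccoc1 | intermediate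
8 | (3S,4R)-3-[2-(furan-3-yl)ethyl]-3,4-dimethyl-2-[(trimethylsilyl)oxy]cyclohexan-1-one (C2 epimers) | C[C@@H]1CCC(=O)C(O[Si](C)(C)C)[C@@]1(C)CCc1ccoc1 | intermediate
9 | (3S,4R)-3-[2-(furan-3-yl)ethyl]-2-hydroxy-3,4-dimethylcyclohexan-1-one (C2 epimers) | C[C@@H]1CCC(=O)C(O)[C@@]1(C)CCc1ccoc1 | intermediate
10 | (4R,5S)-5-formyl-7-(furan-3-yl)-4,5-dimethylheptanoic acid | C[C@H](CCC(=O)O)[C@](C)(CCc1ccoc1)C=O | intermediate
11 | (4R,5S)-7-(furan-3-yl)-5-(hydroxymethyl)-4,5-dimethylheptanoic acid | C[C@H](CCC(=O)O)[C@](C)(CCc1ccoc1)CO | intermediate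
12 | tert-butyldimethylsilyl (4R,5S)-5-{[(tert-butyldimethylsilyl)oxy]methyl}-7-(furan-3-yl)-4,5-dimethylheptanoate | C[C@H](CCC(=O)O[Si](C)(C)C(C)(C)C)[C@](C)(CCc1ccoc1)CO[Si](C)(C)C(C)(C)C | intermediate
13 | (4R,5S)-5-{[(tert-butyldimethylsilyl)oxy]methyl}-7-(furan-3-yl)-4,5-dimethylheptanoic acid | C[C@H](CCC(=O)O)[C@](C)(CCc1ccoc1)CO[Si](C)(C)C(C)(C)C | intermediate
14 | 2-thioxopyridin-1(2H)-yl ester of acid 13 (Barton ester) | C[C@H](CCC(=O)On1ccccc1=S)[C@](C)(CCc1ccoc1)CO[Si](C)(C)C(C)(C)C | intermediate
15 | tert-butyl({(2S,3R)-2-[2-(furan-3-yl)ethyl]-5-iodo-2,3-dimethylpentyl}oxy)dimethylsilane | C[C@H](CCI)[C@](C)(CCc1ccoc1)CO[Si](C)(C)C(C)(C)C | intermediate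
16 | hexabutylditin | CCCC[Sn](CCCC)(CCCC)[Sn](CCCC)(CCCC)CCCC | starting material
17 | (Z)-1,2-bis(tributylstannyl)ethene | CCCC[Sn](CCCC)(CCCC)/C=C\[Sn](CCCC)(CCCC)CCCC | intermediate
18 | [(3R,4S)-5-[(tert-butyldimethylsilyl)oxy]-4-[2-(furan-3-yl)ethyl]-3,4-dimethylpentyl]lithium | C[C@H](CC[Li])[C@](C)(CCc1ccoc1)CO[Si](C)(C)C(C)(C)C | intermediate
19 | lithium 9-methoxy-9-[(3R,4S)-5-[(tert-butyldimethylsilyl)oxy]-4-[2-(furan-3-yl)ethyl]-3,4-dimethylpentyl]-9-boranuidabicyclo[3.3.1]nonane | [Li+].CO[B-]1(CC[C@@H](C)[C@](C)(CCc2ccoc2)CO[Si](C)(C)C(C)(C)C)C2CCCC1CCC2 | intermediate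
20 | 3,4-dibromofuran-2(5H)-one | O=C1OCC(Br)=C1Br | starting material
21 | 3-bromo-4-[(3R,4S)-5-[(tert-butyldimethylsilyl)oxy]-4-[2-(furan-3-yl)ethyl]-3,4-dimethylpentyl]furan-2(5H)-one | O=C1OCC(CC[C@@H](C)[C@](C)(CCc2ccoc2)CO[Si](C)(C)C(C)(C)C)=C1Br | intermediate
22 | 4-[(3R,4S)-5-[(tert-butyldimethylsilyl)oxy]-4-[2-(furan-3-yl)ethyl]-3,4-dimethylpentyl]-3-[(Z)-2-(tributylstannyl)ethenyl]furan-2(5H)-one | O=C1OCC(CC[C@@H](C)[C@](C)(CCc2ccoc2)CO[Si](C)(C)C(C)(C)C)=C1/C=C\[Sn](CCCC)(CCCC)CCCC | intermediate
23 | 4-[(3R,4S)-4-[2-(furan-3-yl)ethyl]-5-hydroxy-3,4-dimethylpentyl]-3-[(Z)-2-(tributylstannyl)ethenyl]furan-2(5H)-one | O=C1OCC(CC[C@@H](C)[C@](C)(CCc2ccoc2)CO)=C1/C=C\[Sn](CCCC)(CCCC)CCCC | intermediate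
24 | (2S,3R)-2-[2-(furan-3-yl)ethyl]-2,3-dimethyl-5-{5-oxo-4-[(Z)-2-(tributylstannyl)ethenyl]-2,5-dihydrofuran-3-yl}pentanal | O=C1OCC(CC[C@@H](C)[C@](C)(CCc2ccoc2)C=O)=C1/C=C\[Sn](CCCC)(CCCC)CCCC | intermediate
25 | 4-[(3R,4S,5E)-4-[2-(furan-3-yl)ethyl]-6-iodo-3,4-dimethylhex-5-en-1-yl]-3-[(Z)-2-(tributylstannyl)ethenyl]furan-2(5H)-one | O=C1OCC(CC[C@@H](C)[C@](C)(CCc2ccoc2)/C=C/I)=C1/C=C\[Sn](CCCC)(CCCC)CCCC | intermediate
26 | ten-membered-ring butenolide (furan-2(5H)-one fused at C1=C2; 3Z,5E,7S,8R in target numbering) | O=C1OCC2=C1/C=C\C=C\[C@@](C)(CCc3ccoc3)[C@H](C)CC2 | intermediate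
27 | sodium (1(10)Z,2Z,4E,6S,7R)-6-[2-(furan-3-yl)ethyl]-10-(hydroxymethyl)-6,7-dimethylcyclodeca-1(10),2,4-triene-1-carboxylate | [Na+].OC/C1=C(C(=O)[O-])/C=C\C=C\[C@@](C)(CCc2ccoc2)[C@H](C)CC1 | intermediate
28 | (1(10)Z,2Z,4E,6S,7R)-10-[(acetyloxy)methyl]-6-[2-(furan-3-yl)ethyl]-6,7-dimethylcyclodeca-1(10),2,4-triene-1-carboxylic acid (CNP0110626.2) | CC(=O)OC/C1=C(C(=O)O)/C=C\C=C\[C@@](C)(CCc2ccoc2)[C@H](C)CC1 | target

**Step count**
Total: 15 steps. Longest linear sequence: 14 steps (steps 1–7 and 9–15); step 8 is a one-step side branch.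

**Steps most likely to fail**

Step 14. Closure of the strained ten-membered triene ring may be slower than intermolecular coupling, protodestannylation, or Z-to-E drift of the dienylstannane. The fallback reverses the polarity of the ring closure; it sets out from aldehyde 24 and comes back at 26. Takai–Utimoto olefination of 24 with CrCl2, LiI and 2-(dichloromethyl)-4,4,5,5-tetramethyl-1,3,2-dioxaborolane in THF would give the (E)-alkenyl pinacolboronate F1 with the tin untouched. Iododestannylation with I2 in CH2Cl2 at 0 °C, with retention, would give the (Z)-dienyl iodide F2. An intramolecular Suzuki–Miyaura coupling (Pd(PPh3)4, TlOEt, THF/H2O, high dilution, 23 °C) would then close C4–C5 to 26. Oxidative addition then takes place at the activated iodide next to the lactone, and thallium-assisted boron transfer is fast at room temperature.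

Step 10. Oxygen nucleophiles may attack the β-carbon of the dibromide, a second alkyl transfer may occur at the α-bromide, or the product may oligomerise through its second tin. The fallback separates the two couplings and changes the nucleophile; it sets out from iodide 15 and comes back at 22. Zinc insertion (Zn dust, LiCl, THF, 40 °C) would give the alkylzinc iodide F3. A base-free Negishi coupling with 20 (Pd(PPh3)4, THF, 0 °C) would give bromobutenolide 21, which is isolated and purified. A separate Stille coupling of 21 with 17 (Pd2(dba)3, AsPh3, CuI, NMP, 40 °C) would then give 22.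

Step 15. Recyclisation to the butenolide may win if the anhydride activates the carboxylate before the hydroxyl is capped, or on acidification. The fallback protects the carboxyl first; it sets out from 26 (through salt 27) and comes back at 28. O-Alkylation of carboxylate 27 with 2-(trimethylsilyl)ethoxymethyl chloride in DMF at 0 °C would give the hydroxy SEM ester F4. Acetylation at once in the same flask (Ac2O, pyridine, DMAP) would give the acetoxy SEM ester F5. Cleavage of the SEM ester with MgBr2·OEt2 in Et2O at 23 °C would then free acid 28 without touching the acetate.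

**Further compounds**
F1 | step 14 | 4-[(3R,4S,5E)-4-[2-(furan-3-yl)ethyl]-3,4-dimethyl-6-(4,4,5,5-tetramethyl-1,3,2-dioxaborolan-2-yl)hex-5-en-1-yl]-3-[(Z)-2-(tributylstannyl)ethenyl]furan-2(5H)-one | O=C1OCC(CC[C@@H](C)[C@](C)(CCc2ccoc2)/C=C/B2OC(C)(C)C(C)(C)O2)=C1/C=C\[Sn](CCCC)(CCCC)CCCC
F2 | step 14 | 4-[(3R,4S,5E)-4-[2-(furan-3-yl)ethyl]-3,4-dimethyl-6-(4,4,5,5-tetramethyl-1,3,2-dioxaborolan-2-yl)hex-5-en-1-yl]-3-[(Z)-2-iodoethenyl]furan-2(5H)-one | O=C1OCC(CC[C@@H](C)[C@](C)(CCc2ccoc2)/C=C/B2OC(C)(C)C(C)(C)O2)=C1/C=C\I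
F3 | step 10 | [(3R,4S)-5-[(tert-butyldimethylsilyl)oxy]-4-[2-(furan-3-yl)ethyl]-3,4-dimethylpentyl]zinc iodide | C[C@H](CC[Zn]I)[C@](C)(CCc1ccoc1)CO[Si](C)(C)C(C)(C)C
F4 | step 15 | [2-(trimethylsilyl)ethoxy]methyl (1(10)Z,2Z,4E,6S,7R)-6-[2-(furan-3-yl)ethyl]-10-(hydroxymethyl)-6,7-dimethylcyclodeca-1(10),2,4-triene-1-carboxylate | OC/C1=C(C(=O)OCOCC[Si](C)(C)C)/C=C\C=C\[C@@](C)(CCc2ccoc2)[C@H](C)CC1
F5 | step 15 | [2-(trimethylsilyl)ethoxy]methyl (1(10)Z,2Z,4E,6S,7R)-10-[(acetyloxy)methyl]-6-[2-(furan-3-yl)ethyl]-6,7-dimethylcyclodeca-1(10),2,4-triene-1-carboxylate | CC(=O)OC/C1=C(C(=O)OCOCC[Si](C)(C)C)/C=C\C=C\[C@@](C)(CCc2ccoc2)[C@H](C)CC1
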